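**The product ratio.** The product of a racemate can be read through one number, the amount of left-handed product over right-handed product. The symmetric case is the zero of the scale: a ratio of one gives an excess of zero, and the single-handed free catalyst moves the flask off it. If the two substrates stay equal, the ratio is the selectivity factor s, and the excess is (s − 1)/(s + 1) at any conversion.

| flask | left-handed substrate | right-handed substrate | coupling partner | free catalyst | precatalyst | remark | time |
|---|---|---|---|---|---|---|---|
| Tuesday's | 1 mM | 1 mM | 2.5 mM | 0.25 µM | 5 µM | run made earlier |  |
| Sunday's | 1 mM | 1 mM | 2.5 mM | 0.38 µM | 5 µM | run made earlier |  |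
| Wednesday's | 1 mM | 1 mM | 2.5 mM | 0.50 µM | 2.5 µM | run made earlier |  |
| theta | 1.0 mM | 1.0 mM | 2.50 mM | 0.50 µM | 5.0 µM |  | 2.5 min |
| epsilon | 1.0 mM | 1.0 mM | 2.50 mM | 0.50 µM | 5.0 µM |  | 0.80 min |

| run | time / min | left-handed product / % | right-handed product / % |
|---|---|---|---|
| Tuesday's | 0.667 | 11.7 | 6.7 |
| Tuesday's | 1.33 | 20.6 | 10.6 |
| Tuesday's | 2.00 | 27.0 | 14.0 |
| Tuesday's | 2.50 | 31.9 | 16.8 |
| Tuesday's | 3.00 | 34.8 | 19.0 |
| Sunday's | 0.250 | 7.5 | 4.4 |
| Sunday's | 0.417 | 11.7 | 7.2 |
| Sunday's | 0.833 | 20.6 | 11.2 |
| Sunday's | 1.50 | 30.4 | 15.6 |
| Sunday's | 3.00 | 41.8 | 21.9 |
| Wednesday's | 0.250 | 9.2 | 4.9 |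
| Wednesday's | 0.833 | 24.3 | 13.3 |
| Wednesday's | 1.33 | 31.5 | 17.8 |
| Wednesday's | 2.00 | 39.0 | 22.1 |
| Wednesday's | 3.00 | 45.9 | 25.9 |

(readings scatter by 0.5 percentage points)

- free catalyst is single-handed; left-handed substrate and right-handed substrate are mirror images of each other, charged as a racemate, each of them at the stated concentration
- an excess is the difference of the two amounts in percent of their sum
- an excess is below zero if the other one leads

- which of the two ends with the higher excess of left-handed product over right-handed product in the product ("neither" if they lie within 2 percentage points) (theta / epsilon / neither)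
- excess of left-handed product over right-handed product in the product at the end, theta
- excess of left-handed product over right-handed product in the product at the end, epsilon

**First instants.** In Sunday's run at 0.250 min I read a ratio of 1.70. This was a loose value, with 0.5 percentage points of scatter on 4.4% of right-handed product.

**The middle.** At 0.833 min Sunday's ratio read 1.84. Without exchange between the substrates, a ratio above one means that the left-handed substrate thins faster, and the ratio then sinks as the run proceeds.

**The end.** At 3.00 min Sunday's ratio read 1.91, which had not sunk. If there had been no exchange, these readings would put the left-handed substrate at 8.20% and the right-handed at 28.1%, both in percent of the two together charged. The ratio of their logarithmic decays would then be 3.14, more than the ratio of the first reading. So I concluded that the substrates interconverted and stayed nearly equal, a dynamic kinetic resolution.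

**My reckoning.** I pooled the last readings of Tuesday's and Sunday's runs, which share the precatalyst charge of theta and epsilon, and took s, the selectivity factor, as 1.87. That gave 30.4% for both flasks.

**The forecast.** It gave 30% (27% to 33%) for theta, 30% (27% to 33%) for epsilon, and neither as the leader, holding that “the product excess stays nearly flat”.

**The result.** Theta ended at 30.0% and epsilon at 29.8%, so the answer was neither.

    coupling partner + free catalyst + left-handed substrate → free catalyst + left-handed product (k = 1.20 × 10⁷ /M²/s)
    precatalyst ⇌ racemization catalyst (K = 0.180, k = 0.0350 /s)
    left-handed substrate + racemization catalyst ⇌ right-handed substrate + racemization catalyst, rate k3*[racemization catalyst]*[left-handed substrate] forward; the back reaction follows from the equilibrium constant (k = 1.30 × 10⁵ /M/s)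
    coupling partner + free catalyst + right-handed substrate → free catalyst + right-handed product (k = 6.30 × 10⁶ /M²/s)

**Carried on.** With 67.1% of the substrates reacted, theta still held an excess of right-handed substrate of 0.845% among what remained. Applying s to that conversion gives 43.7% of left-handed product, and theta held 43.6%. In the neighbour flask, epsilon with 0.0012 mM of precatalyst, s gives 30.4% and the flask gave 27.8%, with 60% of the left-handed substrate left against 67% of the right-handed.

(The numbers in the tables were computed with constants of no real substance, and the scatter is random.)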